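The runs were generated by integration for an exercise; scatter was added.

Two times stand against each other here: the time on which the exchange relaxes, and the time at which the flask is read.

all flasks: starting complex 0.24 M (fed, over 5.0 h); incoming ligand 0.216 M

| flask | leaving ligand | remark | time |
|---|---|---|---|
| grey | 2.4 M | run made earlier |  |
| flask | 1.20 M |  | 2.0 d |

grey run (percent of the starting complex charged)

| time / h | complex with one exchanged / % | starting complex / % |
|---|---|---|
| 1.33 | 1.4 | 26.6 |
| 4.00 | 4.1 | 77.8 |
| 6.00 | 5.1 | 94.1 |
| 10.0 | 8.9 | 90.1 |
| 15.0 | 10.7 | 89.1 |

(scatter of a reading: 0.5 percentage points)

- complex with one exchanged present at 2.0 d, in percent of the starting complex charged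
- starting complex present at 2.0 d, in percent of the starting complex charged

- a reading or a percentage of complex with one exchanged counts all its forms, free or not
- percentages count the whole charge, also what has not yet gone in
- no earlier run changes the charge of leaving ligand; that part of a forecast is a guess

After the feed in the grey run, the rise of complex with one exchanged slows, and its last two slopes give a relaxation time of about 4.64 h. The flask is read at 2.0 d, about ten times longer, so this reckoning assumes thermodynamic control for it, a balance rather than a speed, though the grey readings stop at 15.0 h.

The last grey reading sums to 99.8% for the two complexes, which reads as one reversible exchange. The balance is then the exchange quotient, complex with one exchanged times leaving ligand over starting complex times incoming ligand. That reading gives 1.53, taken while the amount was still rising.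

The flask has half the leaving ligand, an untested change, and this reckoning puts it at 17.6% complex with one exchanged. The forecast says more, 19.5% with 80.5% starting complex, and holds that “At 48 h the run should be at equilibrium”.

The flask gives 19.4% complex with one exchanged and 79.1% starting complex.

    complex with two exchanged + incoming ligand ⇌ leaving ligand + complex with three exchanged (K = 2.70, k = 0.00590 L mol⁻¹ h⁻¹)
    complex with one exchanged + incoming ligand ⇌ leaving ligand + complex with two exchanged (K = 1.70, k = 0.0380 L mol⁻¹ h⁻¹)
    crystals ⇌ complex with one exchanged, rate k3*(cs3 - [complex with one exchanged]) while solid is left; crystals form when [complex with one exchanged] > cs3 (solubility = 30.0 mM, k = 0.260 h⁻¹)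
    starting complex + incoming ligand ⇌ leaving ligand + complex with one exchanged (K = 2.10, k = 0.110 L mol⁻¹ h⁻¹)
    incoming ligand ⇌ dormant form (K = 3.30, k = 0.0110 h⁻¹)

Of that complex with one exchanged, 6.76% stands as crystals. With these taken out, the end state of the flask gives a quotient of 2.08, higher than the grey reading. The state at 2.0 d is not the end of this flask, which holds 7.35% complex with one exchanged at 20.0 d. For a neighbour flask charged with 2.0 M leaving ligand, the grey quotient gives 12.3%, and that neighbour, with 0% crystals, holds 10.9%.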